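**Retrosynthetic overview**
1. Target 35 comes from desilylation of 34. Compound 34 comes from oxidation of the macrocyclic diol 32, whose C3 ketone closes on the C10 hydroxyl to give the hemiketal. Diol 32 comes from a Nozaki–Hiyama–Kishi closure of C3–C4, so the ten-membered carbocycle is formed last.
2. Diol 32 comes from the cis-α-methylene-γ-butyrolactone 30. Lactone 30 comes from a zinc Barbier union at C6–C7 of allyl bromide 21 (C1–C3, C7–C14) with the (Z)-iodo-enal 26 (C4–C6, C15).
3. Bromide 21 comes from aldehyde 17, which comes from Baeyer–Villiger cleavage of a temporary C3–C7 bond in the 8-oxabicyclo[3.2.1]octan-2-one 13.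
4. Bicycle 13 comes from the acyclic diazoketone 10 and ethylene gas by a cyclic carbonyl-ylide [3+2] cycloaddition that forms C1–C10 and C2–C3 together. The enabling feature lies in the oxolane ring (O, C3, C2, C1, C10): its oxygen is flanked by the two carbons that hold the C1–C2 ethano unit, so C3–O–C10 is a carbonyl-ylide triad. C7 lies three bonds from C10 (C10–C9–C8–C7), so a temporary C3–C7 bond makes the ylide six-membered and places C8 on it as the control element.
5. Ring order: temporary oxanone plus oxolane (step 5), oxanone cut (step 6), lactone (step 14), carbocycle (step 15), oxygen bridge re-closed as hemiketal (step 16). All stereocentres descend from one proline aldol (C8).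

Key step: step 5

Assumption: germacrane numbering of the target (lactone O on C6, ester O on C8, bridge C3–O–C10; target = 3S,4Z,6S,7R,8R,10R) is used for all intermediates. The acetal or lactol carbon C3 of 15–17, 20, 21 and 27–30, carbinol C7 of 20 and carbinol C3 of 32 are epimer mixtures that converge later, so they carry no stereo mark.

Step 1
Reactants: 1 acetone; 2 ethyl glyoxylate
Product: 3 ethyl (2R)-2-hydroxy-4-oxopentanoate
Conditions: L-proline (20 mol %), acetone as solvent, rt
Reagents that add atoms: none
Why: Proline-catalysed direct asymmetric aldol reaction, in which the enamine of acetone adds to the activated aldehyde through the hydrogen-bonded chair-like transition state and L-proline should direct attack to the face that gives the (R)-carbinol, the future C8.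

Step 2
Reactants: 3 ethyl (2R)-2-hydroxy-4-oxopentanoate
Product: 4 (2R)-2-hydroxy-4-oxopentanoic acid
Conditions: pig liver esterase (a carboxylesterase), phosphate buffer pH 7, 25 °C
Reagents that add atoms: water, O
Why: Enzymatic ester hydrolysis at neutral pH should free the acid without the retro-aldol cleavage or dehydration that hydroxide would risk on this β-hydroxy ketone, and C8 is untouched.

Step 3
Reactants: 4 (2R)-2-hydroxy-4-oxopentanoic acid; 5 isobutyryl chloride
Product: 6 (2R)-2-(isobutyryloxy)-4-oxopentanoic acid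
Conditions: pyridine, CH2Cl2, 0 °C; aqueous work-up
Reagents that add atoms: none
Why: O-acylation of the secondary alcohol (any mixed anhydride at the carboxyl group is hydrolysed on work-up) installs the natural C8 ester early, at low temperature so that β-elimination to the enone is avoided.

Step 4
Reactants: 6 (2R)-2-(isobutyryloxy)-4-oxopentanoic acid; 7 (trimethylsilyl)diazomethane
Product: 10 (3R)-1-diazo-2,5-dioxohexan-3-yl isobutyrate, via mixed anhydride 8 (not isolated), via silyl diazoketone 9 (not isolated)
Conditions: ClCO2Et, N-methylmorpholine, THF, −20 °C; then 7, THF/MeCN, 0 °C to rt; aqueous work-up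
Reagents that add atoms: ethyl chloroformate, CCOC(=O)Cl (its atoms appear only in 8)
Why: Acylation of a diazoalkane by a mixed carbonic anhydride (Arndt–Eistert-type diazoketone synthesis) avoids the cyclic pseudo-chloride that γ-keto acids give with chlorinating agents; the C-silyl group is lost on work-up and the diazo carbon becomes C3.

Step 5
Reactants: 10 (3R)-1-diazo-2,5-dioxohexan-3-yl isobutyrate; 11 ethylene
Product: 13 (1S,3R,5R)-5-methyl-2-oxo-8-oxabicyclo[3.2.1]octan-3-yl isobutyrate, via carbonyl ylide 12 (not isolated)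
Conditions: Rh2(OAc)4 (1 mol %), ethylene (40 bar, autoclave), CH2Cl2, 25 °C, 10 added over 6 h
Reagents that add atoms: none
Why: Rh2(OAc)4 expels N2 from 10 and the electrophilic dirhodium carbenoid at C3 is captured by a lone pair of the C10 ketone oxygen, which closes the temporary oxanone ring (O, C10, C9, C8, C7, C3) as the cyclic carbonyl ylide 12; ethylene then adds suprafacially across C3 and C10 in a concerted [3+2] cycloaddition that forms C2–C3 and C1–C10 at once. The closest known reaction type is the tandem carbonyl-ylide formation/1,3-dipolar cycloaddition of 1-diazoalkane-2,5-diones with alkenes, and addition of carbonyl ylides to ethylene itself is known from thermally opened oxiranes. Ring closures: the oxanone ring forms by intramolecular attack of oxygen on the carbenoid (six-membered), while the oxolane ring (O, C3, C2, C1, C10) and the seven-membered carbocycle form in the cycloaddition. Stereocontrol: C3 and C10 are tied cis by the suprafacial addition, and their absolute sense is set by C8, because ethylene should approach the nearly flat ylide on the face opposite the isobutyryloxy group, which ends exo (equatorial) and anti to the new ethano bridge, the relation the target needs between C8 and C10. Selectivity needed: the carbenoid must be captured by the ketone and not by the ester carbonyl (the ketone oxygen is the better donor and ylide formation is reversible), and 12 must be trapped before dimerisation or proton shift (slow addition, high ethylene pressure); because ethylene is symmetric there is no regio- or endo/exo question and no activating group has to be removed afterwards.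

Step 6
Reactants: 13 (1S,3R,5R)-5-methyl-2-oxo-8-oxabicyclo[3.2.1]octan-3-yl isobutyrate
Product: 14 (1R,4R,6R)-6-methyl-3-oxo-2,9-dioxabicyclo[4.2.1]nonan-4-yl isobutyrate
Conditions: mCPBA, CH2Cl2, 0 °C to rt
Reagents that add atoms: mCPBA, O=C(OO)c1cccc(Cl)c1
Why: Baeyer–Villiger oxidation, in which the bridgehead carbon C3 that bears the ring oxygen should migrate (the acyloxy-bearing C8 is deactivated) with retention, so the temporary C3–C7 bond is replaced by C3–O and C3 reaches the aldehyde oxidation level.

Step 7
Reactants: 14 (1R,4R,6R)-6-methyl-3-oxo-2,9-dioxabicyclo[4.2.1]nonan-4-yl isobutyrate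
Product: 16 S-ethyl (2R)-2-(isobutyryloxy)-3-[(2R)-5-methoxy-2-methyloxolan-2-yl]propanethioate, via lactol thioester 15 (not isolated)
Conditions: EtSH, Et3N, CH2Cl2, rt; evaporate; MeOH, TsOH·H2O (cat.), rt
Reagents that add atoms: ethanethiol, CCS; methanol, CO
Why: Acyl transfer followed by acetalisation; the carbonyl of 14 is an activated (acylal) ester inside a bridged seven-membered lactone, so thiolate should open it selectively beside the isobutyrate, and acid-catalysed acetalisation of the released lactol masks C3.

Step 8
Reactants: 16 S-ethyl (2R)-2-(isobutyryloxy)-3-[(2R)-5-methoxy-2-methyloxolan-2-yl]propanethioate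
Product: 17 (2R)-1-[(2R)-5-methoxy-2-methyloxolan-2-yl]-3-oxopropan-2-yl isobutyrate
Conditions: Et3SiH, Pd/C (10 wt %), acetone, rt
Reagents that add atoms: none
Why: Fukuyama reduction, in which zerovalent palladium inserts into the C–S bond and the acylpalladium is reduced by the silane, so only the thioester goes to the aldehyde (C7) while isobutyrate and acetal survive.

Step 9
Reactants: 17 (2R)-1-[(2R)-5-methoxy-2-methyloxolan-2-yl]-3-oxopropan-2-yl isobutyrate; 18 methyl propiolate
Product: 20 methyl (4R)-3-hydroxy-4-(isobutyryloxy)-5-[(2R)-5-methoxy-2-methyloxolan-2-yl]-2-methylidenepentanoate, via vinylalane 19 (not isolated)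
Conditions: iBu2AlH, HMPA, THF, 0 °C, 18; then 17, 0 °C to rt; aqueous work-up
Reagents that add atoms: diisobutylaluminium hydride, CC(C)C[AlH]CC(C)C (its atoms other than H appear only in 19)
Why: Regioselective hydroalumination of the propiolate gives the α-aluminated acrylate, which adds 1,2 to the aldehyde to give the Morita–Baylis–Hillman-type adduct without amine base, so the α-acyloxy aldehyde should not epimerise; the new C7 carbinol centre is erased in step 10.

Step 10
Reactants: 20 methyl (4R)-3-hydroxy-4-(isobutyryloxy)-5-[(2R)-5-methoxy-2-methyloxolan-2-yl]-2-methylidenepentanoate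
Product: 21 methyl (2Z,4R)-2-(bromomethyl)-4-(isobutyryloxy)-5-[(2R)-5-methoxy-2-methyloxolan-2-yl]pent-2-enoate
Conditions: NBS, Me2S, CH2Cl2, 0 °C to rt
Reagents that add atoms: N-bromosuccinimide, O=C1CCC(=O)N1Br
Why: Activation of the allylic alcohol as an alkoxysulfonium salt (Corey–Kim-type reagent) and SN2′ attack of bromide at the methylidene carbon give the rearranged primary allyl bromide, with the (Z) isomer (C8 cis to CH2Br, trans to the ester) favoured by allylic strain.

Step 11
Reactants: 22 but-2-yne-1,4-diol
Product: 23 4-[(tert-butyldiphenylsilyl)oxy]but-2-yn-1-ol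
Conditions: TBDPSCl (0.3 equiv), imidazole, DMF, 0 °C to rt
Reagents that add atoms: tert-butyl(chloro)diphenylsilane, CC(C)(C)[Si](Cl)(c1ccccc1)c1ccccc1
Why: Statistical monosilylation of the symmetrical diol, used in excess.

Step 12
Reactants: 23 4-[(tert-butyldiphenylsilyl)oxy]but-2-yn-1-ol
Product: 25 (2Z)-4-[(tert-butyldiphenylsilyl)oxy]-3-iodobut-2-en-1-ol, via vinylalanate 24 (not isolated)
Conditions: NaAlH2(OCH2CH2OMe)2, THF, 0 °C; then I2, −78 °C to 0 °C
Reagents that add atoms: iodine, II; sodium bis(2-methoxyethoxy)aluminium hydride, [Na+].COCCO[AlH2-]OCCOC (its atoms other than H appear only in 24)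
Why: Hydroxyl-directed trans-hydroalumination of the propargylic alcohol places aluminium on the distal alkyne carbon inside a five-membered alanate, and iodinolysis with retention gives the (Z)-vinyl iodide, which fixes the C4=C5 geometry of the target.

Step 13
Reactants: 25 (2Z)-4-[(tert-butyldiphenylsilyl)oxy]-3-iodobut-2-en-1-ol
Product: 26 (2Z)-4-[(tert-butyldiphenylsilyl)oxy]-3-iodobut-2-enal
Conditions: MnO2, CH2Cl2, rt
Reagents that add atoms: none
Why: Selective allylic alcohol oxidation with MnO2 under neutral conditions should keep the alkene geometry and the C–I bond.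

Step 14
Reactants: 21 methyl (2Z,4R)-2-(bromomethyl)-4-(isobutyryloxy)-5-[(2R)-5-methoxy-2-methyloxolan-2-yl]pent-2-enoate; 26 (2Z)-4-[(tert-butyldiphenylsilyl)oxy]-3-iodobut-2-enal
Product: 30 cis-lactone lactol (C6/C7/C8/C10 as in the target), via allylzinc bromide 27 (not isolated), via hydroxy ester 28 (not isolated), via lactone acetal 29 (not isolated)
Conditions: Zn dust, THF/sat. aq. NH4Cl, 0 °C to rt; then TsOH·H2O (cat.), THF/H2O, rt
Reagents that add atoms: zinc, [Zn] (appears only in 27); water, O
Why: Zinc Barbier allylation (SE2′) through a Zimmerman–Traxler chair, in which the C8 substituent cis to CH2Zn should place C6–O and C7–C8 syn (the cis-lactone after acid-induced lactonisation), and with H8 eclipsing the alkene (allylic 1,3-strain) the enal should attack C7 anti to the C9 chain to give the C7/C8 relation of the target; the same acid hydrolyses the methyl acetal.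

Step 15
Reactants: 30 cis-lactone lactol
Product: 32 macrocyclic 3,10-diol (ten-membered ring and 4Z alkene; C6/C7/C8/C10 as in the target), via hydroxy aldehyde 31 (not isolated)
Conditions: CrCl2 (8 equiv), NiCl2 (2 mol %), DMSO/THF, 0.002 M, rt, slow addition
Reagents that add atoms: none
Why: Nozaki–Hiyama–Kishi reaction, in which zerovalent nickel inserts into the vinyl C–I bond with retention of geometry and transmetalation gives the vinyl species of trivalent chromium; this adds chemoselectively to the small equilibrium share of open aldehyde 31 and tolerates esters, lactone and free hydroxyl, and the new C3 carbinol centre is erased in step 16.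

Step 16
Reactants: 32 macrocyclic 3,10-diol
Product: 34 15-O-(tert-butyldiphenylsilyl) ether of the target, via hydroxy enone 33 (not isolated)
Conditions: Dess–Martin periodinane, CH2Cl2, 0 °C to rt
Reagents that add atoms: none
Why: Dess–Martin oxidation of the secondary allylic alcohol (the tertiary C10 hydroxyl cannot react) gives enone 33, whose C3 carbonyl is attacked transannularly by the C10 hydroxyl; the bridge can only close cis across the oxolane, so C10 dictates the (S) configuration of hemiketal carbon C3.

Step 17
Reactants: 34 15-O-(tert-butyldiphenylsilyl) ether of the target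
Product: 35 target CNP0282937.2
Conditions: HF·pyridine, pyridine, THF, 0 °C to rt
Reagents that add atoms: none
Why: Fluoride-induced silyl ether cleavage under buffered conditions should spare the hemiketal, the isobutyrate and the α-methylene lactone.

**Compound list**
1 | acetone | CC(C)=O | starting material
2 | ethyl glyoxylate | CCOC(=O)C=O | starting material
3 | ethyl (2R)-2-hydroxy-4-oxopentanoate | CC(=O)C[C@@H](O)C(=O)OCC | intermediate
4 | (2R)-2-hydroxy-4-oxopentanoic acid | CC(=O)C[C@@H](O)C(=O)O | intermediate
5 | isobutyryl chloride | CC(C)C(=O)Cl | starting material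
6 | (2R)-2-(isobutyryloxy)-4-oxopentanoic acid | CC(=O)C[C@@H](OC(=O)C(C)C)C(=O)O | intermediate
7 | (trimethylsilyl)diazomethane | C[Si](C)(C)C=[N+]=[N-] | starting material
8 | mixed ethyl carbonic anhydride of 6 | CC(=O)C[C@@H](OC(=O)C(C)C)C(=O)OC(=O)OCC | intermediate
9 | 1-trimethylsilyl derivative of 10 | CC(=O)C[C@@H](OC(=O)C(C)C)C(=O)C(=[N+]=[N-])[Si](C)(C)C | intermediate
10 | (3R)-1-diazo-2,5-dioxohexan-3-yl isobutyrate | CC(=O)C[C@@H](OC(=O)C(C)C)C(=O)C=[N+]=[N-] | intermediate
11 | ethylene | C=C | starting material
12 | six-membered carbonyl ylide (C10=O+–C3H−, C8 R) | CC1=[O+][CH-]C(=O)[C@H](OC(=O)C(C)C)C1 | intermediate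
13 | (1S,3R,5R)-5-methyl-2-oxo-8-oxabicyclo[3.2.1]octan-3-yl isobutyrate | O=C1[C@@H]2CC[C@](C)(C[C@H]1OC(=O)C(C)C)O2 | intermediate
14 | (1R,4R,6R)-6-methyl-3-oxo-2,9-dioxabicyclo[4.2.1]nonan-4-yl isobutyrate | O=C1O[C@@H]2CC[C@](C)(C[C@H]1OC(=O)C(C)C)O2 | intermediate
15 | S-ethyl (2R)-3-[(2R)-5-hydroxy-2-methyloxolan-2-yl]-2-(isobutyryloxy)propanethioate | CCSC(=O)[C@H](OC(=O)C(C)C)C[C@@]1(C)CCC(O)O1 | intermediate
16 | S-ethyl (2R)-2-(isobutyryloxy)-3-[(2R)-5-methoxy-2-methyloxolan-2-yl]propanethioate | CCSC(=O)[C@H](OC(=O)C(C)C)C[C@@]1(C)CCC(OC)O1 | intermediate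
17 | (2R)-1-[(2R)-5-methoxy-2-methyloxolan-2-yl]-3-oxopropan-2-yl isobutyrate | O=C[C@H](OC(=O)C(C)C)C[C@@]1(C)CCC(OC)O1 | intermediate
18 | methyl propiolate | C#CC(=O)OC | starting material
19 | [1-(methoxycarbonyl)ethenyl]diisobutylaluminium | C=C(C(=O)OC)[Al](CC(C)C)CC(C)C | intermediate
20 | methyl (4R)-3-hydroxy-4-(isobutyryloxy)-5-[(2R)-5-methoxy-2-methyloxolan-2-yl]-2-methylidenepentanoate | C=C(C(=O)OC)C(O)[C@H](OC(=O)C(C)C)C[C@@]1(C)CCC(OC)O1 | intermediate
21 | methyl (2Z,4R)-2-(bromomethyl)-4-(isobutyryloxy)-5-[(2R)-5-methoxy-2-methyloxolan-2-yl]pent-2-enoate | COC(=O)/C(CBr)=C/[C@H](OC(=O)C(C)C)C[C@@]1(C)CCC(OC)O1 | intermediate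
22 | but-2-yne-1,4-diol | OCC#CCO | starting material
23 | 4-[(tert-butyldiphenylsilyl)oxy]but-2-yn-1-ol | OCC#CCO[Si](c1ccccc1)(c1ccccc1)C(C)(C)C | intermediate
24 | cyclic sodium vinylalanate (five-membered ring Al, O, C6, C5, C4) | [Na+].COCCO[Al-]1(OCCOC)OCC=C1CO[Si](c1ccccc1)(c1ccccc1)C(C)(C)C | intermediate
25 | (2Z)-4-[(tert-butyldiphenylsilyl)oxy]-3-iodobut-2-en-1-ol | OC/C=C(\I)CO[Si](c1ccccc1)(c1ccccc1)C(C)(C)C | intermediate
26 | (2Z)-4-[(tert-butyldiphenylsilyl)oxy]-3-iodobut-2-enal | O=C/C=C(\I)CO[Si](c1ccccc1)(c1ccccc1)C(C)(C)C | intermediate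
27 | allylzinc bromide from 21 | COC(=O)/C(C[Zn]Br)=C/[C@H](OC(=O)C(C)C)C[C@@]1(C)CCC(OC)O1 | intermediate
28 | open Barbier adduct, syn hydroxy ester (C6–OH free, C6/C7/C8/C10 as in the target) | C=C(C(=O)OC)[C@@H]([C@@H](O)/C=C(\I)CO[Si](c1ccccc1)(c1ccccc1)C(C)(C)C)[C@H](OC(=O)C(C)C)C[C@@]1(C)CCC(OC)O1 | intermediate
29 | cis-α-methylene-γ-butyrolactone with (Z)-iodoalkenyl group on C6 and methyl acetal at C3 | C=C1C(=O)O[C@@H](/C=C(\I)CO[Si](c2ccccc2)(c2ccccc2)C(C)(C)C)[C@H]1[C@H](OC(=O)C(C)C)C[C@@]1(C)CCC(OC)O1 | intermediate
30 | cis-lactone lactol (as 29, C3–OH) | C=C1C(=O)O[C@@H](/C=C(\I)CO[Si](c2ccccc2)(c2ccccc2)C(C)(C)C)[C@H]1[C@H](OC(=O)C(C)C)C[C@@]1(C)CCC(O)O1 | intermediate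
31 | open hydroxy aldehyde form of 30 (C3 aldehyde, C10 tertiary alcohol) | C=C1C(=O)O[C@@H](/C=C(\I)CO[Si](c2ccccc2)(c2ccccc2)C(C)(C)C)[C@H]1[C@H](OC(=O)C(C)C)C[C@](C)(O)CCC=O | intermediate
32 | macrocyclic 3,10-diol, 15-O-TBDPS, 4Z | C=C1C(=O)O[C@H]2/C=C(/CO[Si](c3ccccc3)(c3ccccc3)C(C)(C)C)C(O)CC[C@@](C)(O)C[C@@H](OC(=O)C(C)C)[C@@H]12 | intermediate
33 | macrocyclic 10-hydroxy-3-enone, 15-O-TBDPS | C=C1C(=O)O[C@H]2/C=C(/CO[Si](c3ccccc3)(c3ccccc3)C(C)(C)C)C(=O)CC[C@@](C)(O)C[C@@H](OC(=O)C(C)C)[C@@H]12 | intermediate
34 | 15-O-(tert-butyldiphenylsilyl) ether of the target | C=C1C(=O)O[C@H]2/C=C(/CO[Si](c3ccccc3)(c3ccccc3)C(C)(C)C)[C@]3(O)CC[C@](C)(C[C@@H](OC(=O)C(C)C)[C@@H]12)O3 | intermediate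
35 | CNP0282937.2, (3S,4Z,6S,7R,8R,10R)-3,10-epoxy-3,15-dihydroxy-8-(isobutyryloxy)germacra-4,11(13)-dien-12,6-olide | C=C1C(=O)O[C@H]2/C=C(/CO)[C@]3(O)CC[C@](C)(C[C@@H](OC(=O)C(C)C)[C@@H]12)O3 | target

**Step count and risks**
Total step count: 17. Longest linear sequence: 14 (steps 1–10 and 14–17).

Steps most likely to fail:

Step 5. Unactivated ethylene may trap the ylide too slowly, so that ylide dimerisation, proton shift or capture of the carbenoid by the ester carbonyl takes over; shielding of one face by the C8 ester may also be incomplete. The fallback sets out from 10 and comes back at 13. Compound 10 is decomposed with Rh2(OAc)4 in toluene in the presence of phenyl vinyl sulfoxide, an activated two-carbon dipolarophile, to give the sulfinyl cycloadduct F1; either regioisomer serves. Heating at 110 °C expels the sulfenic acid by syn elimination, which cannot run towards the bridgeheads, and gives the bicyclic alkene F2. Hydrogenation (H2, Pd/C, EtOAc) of the strained C1=C2 bond returns to 13.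

Step 14. The allylzinc carries an acyloxy leaving group on C8, so reductive 1,4-elimination to a diene may compete with carbonyl addition. Metallotropic equilibration may also erode the alkene geometry, and with it the syn and facial selectivity. The fallback sets out from 21 and comes back at 29. Borylation of 21 (B2pin2, CuCl, LiCl, KOAc, DMF, rt) gives the non-reducing, configurationally stable allylboronate F3. Thermal allylboration of 26 with F3 (toluene, 80–100 °C) runs through the closed six-membered transition state, and the borate lactonises to 29. The acid hydrolysis of step 14 then follows.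

Step 15. Closure of the strained ten-membered ring may be slower than protodemetalation of the vinylchromium species or intermolecular coupling, all the more because the aldehyde is largely hidden as lactol. The fallback sets out from 21 and comes back at 34, and it closes the ring at C4=C5 instead.
- Barbier reaction of 21 with acrolein under the conditions of step 14 gives the vinyl lactol F4.
- 2-Bromoprop-2-en-1-ol is silylated (TBDPSCl, imidazole) to the bromoallyl silyl ether F5.
- Intermolecular Nozaki–Hiyama–Kishi coupling of F4 with F5 (CrCl2, cat. NiCl2, DMF) gives the acyclic diol F6.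
- Dess–Martin oxidation gives the hydroxy enone diene F7, in equilibrium with its hemiketal.
- Ring-closing metathesis (second-generation Hoveyda–Grubbs catalyst, toluene, 80 °C, high dilution) joins the C4 methylidene and the C5 vinyl group, while the electron-poor α-methylene lactone stays out. The medium ring and the oxygen bridge should enforce the Z alkene of 34.

**Further compounds**
F1 | step 5 | 5-methyl-2-oxo-7-(phenylsulfinyl)-8-oxabicyclo[3.2.1]octan-3-yl isobutyrate (ring stereocentres as in 13) | O=C1[C@@H]2C(S(=O)c3ccccc3)C[C@](C)(C[C@H]1OC(=O)C(C)C)O2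
F2 | step 5 | 5-methyl-2-oxo-8-oxabicyclo[3.2.1]oct-6-en-3-yl isobutyrate (stereocentres as in 13) | O=C1[C@@H]2C=C[C@](C)(C[C@H]1OC(=O)C(C)C)O2
F3 | step 14 | pinacol allylboronate corresponding to 21 (CH2Bpin in place of CH2Br, same alkene geometry) | COC(=O)/C(CB1OC(C)(C)C(C)(C)O1)=C/[C@H](OC(=O)C(C)C)C[C@@]1(C)CCC(OC)O1
F4 | step 15 | cis-lactone lactol with a vinyl group on C6 | C=C1C(=O)O[C@@H](C=C)[C@H]1[C@H](OC(=O)C(C)C)C[C@@]1(C)CCC(O)O1
F5 | step 15 | [(2-bromoprop-2-en-1-yl)oxy](tert-butyl)diphenylsilane | C=C(Br)CO[Si](c1ccccc1)(c1ccccc1)C(C)(C)C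
F6 | step 15 | acyclic 3,10-diol diene (C4 methylidene, C5 vinyl) | C=C1C(=O)O[C@@H](C=C)[C@H]1[C@H](OC(=O)C(C)C)C[C@](C)(O)CCC(O)C(=C)CO[Si](c1ccccc1)(c1ccccc1)C(C)(C)C
F7 | step 15 | acyclic 10-hydroxy-3-enone diene | C=C1C(=O)O[C@@H](C=C)[C@H]1[C@H](OC(=O)C(C)C)C[C@](C)(O)CCC(=O)C(=C)CO[Si](c1ccccc1)(c1ccccc1)C(C)(C)C
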